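**Retrosynthetic overview**

1. Target 16 comes from flavanone 15 by chelation-controlled removal of the C5 O-methyl group; 15 comes from 4-methoxyflavan 13 by adjusting C4 (OMe → OH → C=O).
2. Ring C of 13 is cut at C3–C4 and O1–C2: ring A salicylaldehyde 6 supplies C4, C4a, C8a and O1, 4-vinylphenol 8 supplies C3, C2 and ring B, and trimethyl orthoformate 9 supplies the C4 methoxy group.
3. Feature used: ring C is the O1–C2–C3–C4 bridge fused to a ring A whose O1, C5-O and C7-O donors stabilise a C4 oxocarbenium ion, and C2 lies para to the free 4'-OH of ring B, so C2 is a latent para-quinone methide carbon.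
4. Aldehyde 6 comes from ortho-formylation of phenol 5, which comes from aromatic Claisen rearrangement of 1,1-dimethylallyl ether 4, made from 3,4,5-trimethoxyphenol 3 and carbonate 2 (from alcohol 1).
5. Ring order: rings A and B are bought; ring C is the only ring formed (step 6).

Key step: step 6

Assumption: the sense of induction of the chiral phosphoric acid cannot be predicted with confidence, so the enantiomer that gives (2S) would be fixed in a test run.

**Step 1**
Reactants: 1 2-methylbut-3-en-2-ol
Product: 2 methyl 2-methylbut-3-en-2-yl carbonate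
Conditions: n-BuLi, THF, –78 °C; then ClCO2Me, –78 °C → rt
Reagents that add atoms: methyl chloroformate, COC(=O)Cl
Why: Acylation of the lithium alkoxide of the tertiary allylic alcohol with a chloroformate is a routine carbonate synthesis and gives an allyl donor that ionises readily on palladium.

**Step 2**
Reactants: 3 3,4,5-trimethoxyphenol; 2 methyl 2-methylbut-3-en-2-yl carbonate
Product: 4 1,2,3-trimethoxy-5-[(2-methylbut-3-en-2-yl)oxy]benzene
Conditions: Pd(PPh3)4 (cat.), 4 Å molecular sieves, THF, 0 °C
Reagents that add atoms: none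
Why: Decarboxylative Tsuji–Trost O-allylation, in which the phenoxide captures the 1,1-dimethylallyl palladium cation at its more substituted terminus under kinetic control at low temperature, the established way to aryl 1,1-dimethylallyl ethers.

**Step 3**
Reactants: 4 1,2,3-trimethoxy-5-[(2-methylbut-3-en-2-yl)oxy]benzene
Product: 5 3,4,5-trimethoxy-2-(3-methylbut-2-enyl)phenol
Conditions: PhNEt2, 130 °C
Reagents that add atoms: none
Why: Aromatic Claisen rearrangement ([3,3]) transfers the allyl unit with transposition of its termini to one of the two equivalent free ortho positions, so the 3-methylbut-2-enyl group ends on carbon and tautomerisation restores the phenol; the amine solvent buffers traces of acid.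

**Step 4**
Reactants: 5 3,4,5-trimethoxy-2-(3-methylbut-2-enyl)phenol
Product: 6 2-hydroxy-4,5,6-trimethoxy-3-(3-methylbut-2-enyl)benzaldehyde
Conditions: MgCl2, Et3N, (CH2O)n, MeCN, 80 °C; then dilute aq HCl
Reagents that add atoms: paraformaldehyde (as formaldehyde), C=O
Why: Casnati–Skattebøl ortho-formylation, in which the magnesium phenoxide delivers formaldehyde to the only free ortho carbon (the para position carries a methoxy group) and a second formaldehyde accepts hydride, under conditions that leave the prenyl olefin alone.

**Step 5**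
Reactants: 7 4-acetoxystyrene
Product: 8 4-vinylphenol
Conditions: K2CO3 (cat.), MeOH, 0 °C → rt; used at once
Reagents that add atoms: none
Why: Base-catalysed methanolysis (transesterification) of the aryl acetate frees the phenol under conditions mild enough to avoid polymerisation of the styrene.

**Step 6**
Reactants: 6 2-hydroxy-4,5,6-trimethoxy-3-(3-methylbut-2-enyl)benzaldehyde; 8 4-vinylphenol; 9 trimethyl orthoformate
Product: 13 (2S)-2-(4-hydroxyphenyl)-4,5,6,7-tetramethoxy-8-(3-methylbut-2-enyl)chroman (both C4 epimers), via dimethyl acetal 10 (not isolated), via oxocarbenium ion 11 (not isolated), via para-quinone methide 12 (not isolated)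
Conditions: the enantiomer of 3,3'-bis(2,4,6-triisopropylphenyl)-1,1'-binaphthyl-2,2'-diyl hydrogen phosphate (10 mol %) that gives (2S)-13, HC(OMe)3 (3 equiv), 5 Å molecular sieves, CH2Cl2, rt; then 8 (1.5 equiv, slow addition), –40 °C
Reagents that add atoms: trimethyl orthoformate (9), COC(OC)OC
Why: Proposed new method: the phosphoric acid turns 6 and the orthoformate into acetal 10 and ionises it to oxocarbenium ion 11 (the O-protonated methoxy ortho-quinone methide, stabilised by O1 and the C5 and C7 methoxy groups); the CH2 terminus of 8 adds to the carbenium carbon to form C3–C4 while the phenolic proton passes to the phosphate, which leaves the neutral para-quinone methide 12, and the ring A hydroxyl then adds to its exocyclic carbon to form O1–C2. The closest known reactions are the acid-promoted three-component annulation of salicylaldehydes, trimethyl orthoformate and styrenes to racemic 4-methoxy-2-arylchromans and chiral phosphoric acid catalysed enantioselective 1,6-additions to para-quinone methides. Ring C closes by a 6-exo-trig oxa-1,6-addition. C2 is set in this closure by the chiral phosphate, which is hydrogen-bonded to the quinone methide carbonyl and to the attacking ring A hydroxyl and so distinguishes the two faces of the methide carbon, whereas C4 forms as both epimers and is erased by the oxidation in step 8. Regiochemistry follows from polarity (nucleophilic styrene terminus on the carbenium carbon, phenol oxygen on the benzylic cation equivalent), and the step needs the acetal to ionise while the prenyl olefin, the C4 ether of the product and the new C2–O1 bond stay intact, which the weak acid, the low temperature and the much greater stabilisation of 11 should secure.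

**Step 7**
Reactants: 13 (2S)-2-(4-hydroxyphenyl)-4,5,6,7-tetramethoxy-8-(3-methylbut-2-enyl)chroman (both C4 epimers)
Product: 14 (2S)-2-(4-hydroxyphenyl)-5,6,7-trimethoxy-8-(3-methylbut-2-enyl)chroman-4-ol (both C4 epimers)
Conditions: 0.1 M aq HCl, THF, 0 °C
Reagents that add atoms: water, O
Why: SN1 solvolysis of the benzylic ether, in which the C4 cation stabilised by O1 and the C5 and C7 methoxy groups should form in dilute acid much faster than C2–O1 ionises or the prenyl olefin is protonated, and water in large excess traps it as the alcohol.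

**Step 8**
Reactants: 14 (2S)-2-(4-hydroxyphenyl)-5,6,7-trimethoxy-8-(3-methylbut-2-enyl)chroman-4-ol (both C4 epimers)
Product: 15 (2S)-2-(4-hydroxyphenyl)-5,6,7-trimethoxy-8-(3-methylbut-2-enyl)chroman-4-one
Conditions: MnO2 (activated, excess), CH2Cl2, rt
Reagents that add atoms: none
Why: MnO2 oxidation of a benzylic alcohol should converge both C4 epimers on one ketone without touching the prenyl olefin, and the neutral heterogeneous medium contains no base that could open the flavanone to a chalcone and racemise C2.

**Step 9**
Reactants: 15 (2S)-2-(4-hydroxyphenyl)-5,6,7-trimethoxy-8-(3-methylbut-2-enyl)chroman-4-one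
Product: 16 (2S)-5-hydroxy-2-(4-hydroxyphenyl)-6,7-dimethoxy-8-(3-methylbut-2-enyl)chroman-4-one
Conditions: BCl3 (3 equiv), CH2Cl2, –78 → –20 °C; then H2O, 0 °C
Reagents that add atoms: none
Why: Chelation-controlled ether cleavage, in which BCl3 bound to the C4 carbonyl oxygen activates only the peri C5 methoxy group for demethylation by chloride at low temperature, while the C6 and C7 methoxy groups and the prenyl olefin (no free hydroxyl beside it) should survive and C2 is not touched.

**Compound list**

1 | 2-methylbut-3-en-2-ol | CC(C)(O)C=C | starting material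
2 | methyl 2-methylbut-3-en-2-yl carbonate | COC(=O)OC(C)(C)C=C | intermediate
3 | 3,4,5-trimethoxyphenol | COc1cc(O)cc(OC)c1OC | starting material
4 | 1,2,3-trimethoxy-5-[(2-methylbut-3-en-2-yl)oxy]benzene | COc1cc(OC(C)(C)C=C)cc(OC)c1OC | intermediate
5 | 3,4,5-trimethoxy-2-(3-methylbut-2-enyl)phenol | COc1cc(O)c(CC=C(C)C)c(OC)c1OC | intermediate
6 | 2-hydroxy-4,5,6-trimethoxy-3-(3-methylbut-2-enyl)benzaldehyde | COc1c(OC)c(C=O)c(O)c(CC=C(C)C)c1OC | intermediate
7 | 4-acetoxystyrene | CC(=O)Oc1ccc(C=C)cc1 | starting material
8 | 4-vinylphenol | C=Cc1ccc(O)cc1 | intermediate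
9 | trimethyl orthoformate | COC(OC)OC | starting material
10 | 2-(dimethoxymethyl)-3,4,5-trimethoxy-6-(3-methylbut-2-enyl)phenol (dimethyl acetal of 6, formed in the flask) | COc1c(OC)c(C(OC)OC)c(O)c(CC=C(C)C)c1OC | intermediate
11 | [2-hydroxy-4,5,6-trimethoxy-3-(3-methylbut-2-enyl)phenyl]methylidene(methyl)oxonium, ion pair with the chiral phosphate (formed in the flask) | COc1c(OC)c(C=[O+]C)c(O)c(CC=C(C)C)c1OC | intermediate
12 | 4-{3-[2-hydroxy-4,5,6-trimethoxy-3-(3-methylbut-2-enyl)phenyl]-3-methoxypropylidene}cyclohexa-2,5-dien-1-one (formed in the flask) | COc1c(OC)c(C(OC)CC=C2C=CC(=O)C=C2)c(O)c(CC=C(C)C)c1OC | intermediate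
13 | (2S)-2-(4-hydroxyphenyl)-4,5,6,7-tetramethoxy-8-(3-methylbut-2-enyl)chroman, both C4 epimers | COc1c(OC)c2c(c(CC=C(C)C)c1OC)O[C@H](c1ccc(O)cc1)CC2OC | intermediate
14 | (2S)-2-(4-hydroxyphenyl)-5,6,7-trimethoxy-8-(3-methylbut-2-enyl)chroman-4-ol, both C4 epimers | COc1c(OC)c2c(c(CC=C(C)C)c1OC)O[C@H](c1ccc(O)cc1)CC2O | intermediate
15 | (2S)-2-(4-hydroxyphenyl)-5,6,7-trimethoxy-8-(3-methylbut-2-enyl)chroman-4-one | COc1c(OC)c2c(c(CC=C(C)C)c1OC)O[C@H](c1ccc(O)cc1)CC2=O | intermediate
16 | (2S)-5-hydroxy-2-(4-hydroxyphenyl)-6,7-dimethoxy-8-(3-methylbut-2-enyl)chroman-4-one | COc1c(O)c2c(c(CC=C(C)C)c1OC)O[C@H](c1ccc(O)cc1)CC2=O | target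

**Step count and risks**

Total step count: 9. Longest linear sequence: 8 steps (steps 1, 2, 3, 4, 6, 7, 8, 9).

Steps most likely to fail:

1. Step 6 (proposed new method). The ring closure may escape catalyst control, either because the C4 centre already present directs the oxa-1,6-addition or because an uncatalysed concerted cycloaddition competes. 4-Vinylphenol may also oligomerise under acid, and C2 may erode by reversible opening of C2–O1.
Fallback with known chemistry, setting out from aldehyde 6 and coming back at flavanone 15. MeMgBr (THF, 0 °C) should add to 6 to give 1-[2-hydroxy-4,5,6-trimethoxy-3-(3-methylbut-2-enyl)phenyl]ethanol F1. MnO2 (CH2Cl2) should oxidise it to 1-[2-hydroxy-4,5,6-trimethoxy-3-(3-methylbut-2-enyl)phenyl]ethanone F2. Me2NCH(OMe)2 (neat, 90 °C) should give the enaminone (E)-3-(dimethylamino)-1-[2-hydroxy-4,5,6-trimethoxy-3-(3-methylbut-2-enyl)phenyl]prop-2-en-1-one F3, which should close with aqueous HCl in CH2Cl2 to 5,6,7-trimethoxy-8-(3-methylbut-2-enyl)chromen-4-one F4. Asymmetric conjugate addition of 4-(tert-butyldimethylsilyloxy)phenylboronic acid would follow, with Pd(OCOCF3)2, (R)-4-tert-butyl-2-(pyridin-2-yl)-4,5-dihydrooxazole (or its enantiomer, whichever gives 2S), NH4PF6 and H2O in ClCH2CH2Cl at 60 °C. It should give (2S)-2-[4-(tert-butyldimethylsilyloxy)phenyl]-5,6,7-trimethoxy-8-(3-methylbut-2-enyl)chroman-4-one F5. HF·pyridine (THF, 0 °C) should then free the phenol to give 15, and step 9 follows unchanged.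

2. Step 7. Ionisation at C4 may be diverted to elimination across C3–C4, to Friedel–Crafts capture of the cation by ring B of a second molecule, or be accompanied by acid opening of C2–O1 with loss of configuration.
Fallback, setting out from 13 and coming back at 15, bypassing the free alcohol and step 8. Ac2O and pyridine should mask the phenol as 4-[(2S)-4,5,6,7-tetramethoxy-8-(3-methylbut-2-enyl)chroman-2-yl]phenyl acetate F6. 2,3-Dichloro-5,6-dicyano-1,4-benzoquinone in CH2Cl2 and pH 7 buffer at 0 °C should abstract hydride from C4, and water should convert the resulting oxocarbenium ion directly into the ketone 4-[(2S)-5,6,7-trimethoxy-8-(3-methylbut-2-enyl)-4-oxochroman-2-yl]phenyl acetate F7. Acidic methanolysis (catalytic AcCl in MeOH, 0 °C → rt) should remove the acetate without base and give 15.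

3. Step 3. At the rearrangement temperature the tertiary allyl–oxygen bond may ionise with loss of the C5 unit, and the ortho-prenylphenol formed may add its hydroxyl across its own olefin to give a 2,2-dimethylchroman.
Fallback, setting out from 3 and coming back at 5, replacing steps 1 to 3 by directed metalation. Chloromethyl methyl ether and i-Pr2NEt (CH2Cl2) should give 1,2,3-trimethoxy-5-(methoxymethoxy)benzene F8. n-BuLi (THF, 0 °C) should lithiate the position between the methoxymethoxy and methoxy groups; transmetalation with CuBr·SMe2 and alkylation with 1-bromo-3-methylbut-2-ene should give 1,2,3-trimethoxy-5-(methoxymethoxy)-4-(3-methylbut-2-enyl)benzene F9. Catalytic HCl in MeOH at rt should remove the acetal to give 5.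

**Further compounds**

F1 | step 6 | 1-[2-hydroxy-4,5,6-trimethoxy-3-(3-methylbut-2-enyl)phenyl]ethanol (racemic) | COc1c(OC)c(C(C)O)c(O)c(CC=C(C)C)c1OC
F2 | step 6 | 1-[2-hydroxy-4,5,6-trimethoxy-3-(3-methylbut-2-enyl)phenyl]ethanone | COc1c(OC)c(C(C)=O)c(O)c(CC=C(C)C)c1OC
F3 | step 6 | (E)-3-(dimethylamino)-1-[2-hydroxy-4,5,6-trimethoxy-3-(3-methylbut-2-enyl)phenyl]prop-2-en-1-one | COc1c(OC)c(C(=O)/C=C/N(C)C)c(O)c(CC=C(C)C)c1OC
F4 | step 6 | 5,6,7-trimethoxy-8-(3-methylbut-2-enyl)chromen-4-one | COc1c(OC)c2c(c(CC=C(C)C)c1OC)OC=CC2=O
F5 | step 6 | (2S)-2-[4-(tert-butyldimethylsilyloxy)phenyl]-5,6,7-trimethoxy-8-(3-methylbut-2-enyl)chroman-4-one | COc1c(OC)c2c(c(CC=C(C)C)c1OC)O[C@H](c1ccc(O[Si](C)(C)C(C)(C)C)cc1)CC2=O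
F6 | step 7 | 4-[(2S)-4,5,6,7-tetramethoxy-8-(3-methylbut-2-enyl)chroman-2-yl]phenyl acetate, both C4 epimers | COc1c(OC)c2c(c(CC=C(C)C)c1OC)O[C@H](c1ccc(OC(C)=O)cc1)CC2OC
F7 | step 7 | 4-[(2S)-5,6,7-trimethoxy-8-(3-methylbut-2-enyl)-4-oxochroman-2-yl]phenyl acetate | COc1c(OC)c2c(c(CC=C(C)C)c1OC)O[C@H](c1ccc(OC(C)=O)cc1)CC2=O
F8 | step 3 | 1,2,3-trimethoxy-5-(methoxymethoxy)benzene | COCOc1cc(OC)c(OC)c(OC)c1
F9 | step 3 | 1,2,3-trimethoxy-5-(methoxymethoxy)-4-(3-methylbut-2-enyl)benzene | COCOc1cc(OC)c(OC)c(OC)c1CC=C(C)C
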